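**Plan**
Retrosynthesis: the C5 methyl ether is kept to the end. Ring C is cut at O1–C2 to a trans-epoxy ketone with a free phenol, and this is cut at O1–C8a and C4–C4a into a ring A aryne and a 3-arylglycidate. The prenyl C–C bond at C6, the C–Si bond and the oxirane (from an E-cinnamate) are cut last.
Enabling feature: on ring A the acyl carbon C4 (on C4a) and the ether oxygen O1 (on C8a) sit on neighbouring carbons, and the oxygen at C5 lies next to C4a. An aryne spanning C4a–C8a is therefore polarised to take oxygen at C8a and carbon at C4a.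
Forward: rings A and B are bought as 3,5-dimethoxyphenol and isovanillin. The oxirane is made on the ring B side chain, the chain is joined to ring A in step 11, ring C closes in step 12 and the C5 ether is cleaved in step 13.
Stereochemistry: the Shi epoxidation of step 9 sets both oxirane carbons (2R,3S). C3 of the target keeps that C–O bond (R) and C2 arises by inversion at the benzylic carbon (S to R), giving the 2,3-trans (2R,3R) compound.
Key step: step 11

Remark: ring atoms carry flavanonol numbers (O1, C2–C4, C4a, C5–C8, C8a) also in the open precursors, and the L-series ketone catalyst of step 9 is assumed to be made separately from L-sorbose by the sequence used for its D-fructose-derived enantiomer.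

**Route**

Step 1
Reactants: 1 3,5-dimethoxyphenol
Product: 2 triisopropyl(3,5-dimethoxyphenoxy)silane
Conditions: TIPSCl, imidazole, DMF, rt
Reagents that add atoms: chlorotriisopropylsilane, CC(C)[Si](Cl)(C(C)C)C(C)C
Why: Silyl ether formation masks the phenol with a bulky, poorly coordinating group that will not direct the coming lithiation to its own ortho positions.

Step 2
Reactants: 2 triisopropyl(3,5-dimethoxyphenoxy)silane, 3 prenyl bromide (1-bromo-3-methylbut-2-ene)
Product: 5 triisopropyl[3,5-dimethoxy-4-(3-methylbut-2-en-1-yl)phenoxy]silane, via aryllithium 4 (not isolated)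
Conditions: n-BuLi, THF, 0 °C → rt; CuI (10 mol %), then 3, −30 °C → rt
Reagents that add atoms: none
Why: Directed ortho-metalation occurs at C6, the only carbon flanked by two methoxy groups, because both ethers coordinate lithium while the hindered silyloxy group does not, and the aryllithium is then allylated by prenyl bromide under copper catalysis, which favours SN2 over SN2' substitution.

Step 3
Reactants: 5 triisopropyl[3,5-dimethoxy-4-(3-methylbut-2-en-1-yl)phenoxy]silane
Product: 6 3,5-dimethoxy-4-(3-methylbut-2-en-1-yl)phenol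
Conditions: Bu4NF (TBAF), AcOH, THF, 0 °C
Reagents that add atoms: none
Why: Fluoride-induced cleavage of the aryl silyl ether is driven by the strong Si–F bond, and the acetic acid protonates the electron-rich phenoxide as it forms.

Step 4
Reactants: 6 3,5-dimethoxy-4-(3-methylbut-2-en-1-yl)phenol
Product: 7 3,5-dimethoxy-4-(3-methylbut-2-en-1-yl)phenyl N-(propan-2-yl)carbamate
Conditions: i-PrNCO, Et3N (cat), CH2Cl2, rt
Reagents that add atoms: isopropyl isocyanate, CC(C)N=C=O
Why: Amine-catalysed addition of the phenol to the isocyanate (carbamoylation) installs an O-carbamate that is a strong ortho-directing group and can later be removed by mild E1cB elimination.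

Step 5
Reactants: 7 3,5-dimethoxy-4-(3-methylbut-2-en-1-yl)phenyl N-(propan-2-yl)carbamate
Product: 11 3,5-dimethoxy-4-(3-methylbut-2-en-1-yl)-2-(trimethylsilyl)phenyl N-(propan-2-yl)carbamate, via N-silyl carbamate 8 (not isolated), via ortho-lithiated carbamate 9 (not isolated), via doubly silylated carbamate 10 (not isolated)
Conditions: TBSOTf, TMEDA, Et2O, 0 °C → rt; n-BuLi, TMEDA, −78 °C; TMSCl, −78 °C → rt; aq NaHSO4
Reagents that add atoms: chlorotrimethylsilane, C[Si](C)(C)Cl
Why: Directed ortho-metalation of the carbamate, made non-acidic by in situ N-silylation, should take place at −78 °C at one of the two equivalent carbons flanked by the carbamate and a methoxy group (C4a) faster than at the benzylic–allylic methylene, and quenching with TMSCl followed by hydrolytic loss of the N-silyl group on work-up gives the C-silylated carbamate.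

Step 6
Reactants: 11 3,5-dimethoxy-4-(3-methylbut-2-en-1-yl)-2-(trimethylsilyl)phenyl N-(propan-2-yl)carbamate
Product: 13 3,5-dimethoxy-4-(3-methylbut-2-en-1-yl)-2-(trimethylsilyl)phenyl trifluoromethanesulfonate, via silylphenol 12 (not isolated)
Conditions: Et2NH, DBU, MeCN, 40 °C; then PhNTf2, rt
Reagents that add atoms: N-phenylbis(trifluoromethanesulfonimide), O=S(=O)(N(c1ccccc1)S(=O)(=O)C(F)(F)F)C(F)(F)F
Why: Base-induced E1cB fragmentation of the N–H carbamate releases isopropyl isocyanate (scavenged by Et2NH) and the phenoxide, which is triflated in the same flask by PhNTf2 so that the protodesilylation-prone electron-rich silylphenol is never isolated.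

Step 7
Reactants: 14 isovanillin (3-hydroxy-4-methoxybenzaldehyde)
Product: 15 4-methoxy-3-(methoxymethoxy)benzaldehyde
Conditions: MOMCl, i-Pr2NEt, CH2Cl2, 0 °C → rt
Reagents that add atoms: chloromethyl methyl ether, COCCl
Why: O-Alkylation of the phenol with MOMCl and a hindered amine base gives an acetal ether that resists hydroxide, fluoride and carbanions and is removed by the acid of step 12.

Step 8
Reactants: 15 4-methoxy-3-(methoxymethoxy)benzaldehyde
Product: 16 ethyl (E)-3-[4-methoxy-3-(methoxymethoxy)phenyl]prop-2-enoate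
Conditions: (EtO)2P(O)CH2CO2Et, NaH, THF, 0 °C → rt
Reagents that add atoms: triethyl phosphonoacetate, CCOC(=O)CP(=O)(OCC)OCC
Why: Horner–Wadsworth–Emmons olefination of the aromatic aldehyde with the stabilised phosphonate anion gives the E-cinnamate through the thermodynamically preferred anti pathway.

Step 9
Reactants: 16 ethyl (E)-3-[4-methoxy-3-(methoxymethoxy)phenyl]prop-2-enoate
Product: 17 ethyl (2R,3S)-3-[4-methoxy-3-(methoxymethoxy)phenyl]oxirane-2-carboxylate
Conditions: 4,5-di-O-acetyl-1,2-O-isopropylidene-β-L-erythro-hexo-2,3-diulo-2,6-pyranose (25 mol %), Oxone (2KHSO5·KHSO4·K2SO4), NaHCO3, Bu4NHSO4 (cat), MeCN–aq Na2EDTA, 0 °C → rt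
Reagents that add atoms: potassium peroxymonosulfate (KHSO5), [K+].[O-]S(=O)(=O)OO
Why: Shi epoxidation, in which the chiral dioxirane formed from the ketone and KHSO5 transfers oxygen to one face of the E-olefin through a spiro transition state, sets C2 (R) and C3 (S) of the trans-glycidate together, the L-series acetate-bearing ketone being chosen because the D-fructose-derived catalysts deliver oxygen to the opposite face of E-cinnamates and because its electron-poor ring resists Baeyer–Villiger decay long enough to epoxidise a conjugated ester.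

Step 10
Reactants: 17 ethyl (2R,3S)-3-[4-methoxy-3-(methoxymethoxy)phenyl]oxirane-2-carboxylate
Product: 18 cesium (2R,3S)-3-[4-methoxy-3-(methoxymethoxy)phenyl]oxirane-2-carboxylate
Conditions: CsOH·H2O (1 equiv), EtOH–H2O, 0 °C; evaporation, azeotropic drying with toluene
Reagents that add atoms: cesium hydroxide, [Cs+].[OH-]
Why: Ester saponification with exactly one equivalent of CsOH at 0 °C gives the carboxylate salt directly, so the decarboxylation-prone free glycidic acid is never generated and both oxirane stereocentres stay untouched.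

Step 11
Reactants: 13 3,5-dimethoxy-4-(3-methylbut-2-en-1-yl)-2-(trimethylsilyl)phenyl trifluoromethanesulfonate, 18 cesium (2R,3S)-3-[4-methoxy-3-(methoxymethoxy)phenyl]oxirane-2-carboxylate
Product: 22 [(2R,3S)-3-[4-methoxy-3-(methoxymethoxy)phenyl]oxiran-2-yl][6-hydroxy-2,4-dimethoxy-3-(3-methylbut-2-en-1-yl)phenyl]methanone, via aryne 19 (not isolated), via aryl anion ester 20 (not isolated), via benzoxete alkoxide 21 (not isolated)
Conditions: CsF, 18-crown-6, THF, 0 °C → rt, 13 added slowly to excess 18; then AcOH, 0 °C
Reagents that add atoms: none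
Why: Proposed new method: fluoride removes the silyl group and triflate departs to give aryne 19, whose C8a (the carbon remote from the C5 methoxy group) should be attacked by the glycidate oxygen so that the charge develops at C4a, where the adjacent C–O bond stabilises it inductively; aryl anion 20 then adds to its own ester carbonyl through the four-membered alkoxide 21, which opens to the ketone as its cesium phenoxide, so that O1–C8a and C4–C4a are formed in one operation before acetic acid frees the phenol. The closest known reaction type is the fluoride-induced insertion of arynes into the C–O bond of simple carboxylic acids to give ortho-hydroxyaryl ketones, together with the anionic 1,3 O-to-C acyl shift of ortho-metalated aryl esters, and an α,β-epoxy acid has not been used in it. No ring is closed in the product (the benzoxete ring is transient) and no stereocentre is created, since both oxirane carbons come unchanged from 18 and neither is attacked or enolised. The selectivity needed is regioselective addition to the aryne, and it is secured by the C5 methoxy group flanking the triple bond at C4a while C8 carries only hydrogen. Acyl transfer must outrun protonation of the aryl anion, which is why the preformed dry cesium salt is used in THF with no acid present, and the phenoxide must be quenched cold before it can open the oxirane at the carbon next to the carbonyl.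

Step 12
Reactants: 22 [(2R,3S)-3-[4-methoxy-3-(methoxymethoxy)phenyl]oxiran-2-yl][6-hydroxy-2,4-dimethoxy-3-(3-methylbut-2-en-1-yl)phenyl]methanone
Product: 23 (2R,3R)-3-hydroxy-2-(3-hydroxy-4-methoxyphenyl)-5,7-dimethoxy-6-(3-methylbut-2-en-1-yl)-2,3-dihydro-4H-chromen-4-one
Conditions: HCl (1.25 M in MeOH), THF, rt → 40 °C
Reagents that add atoms: none
Why: Acid-catalysed intramolecular epoxide opening in the 6-endo mode, the established closure of ortho-oxygenated chalcone epoxides to trans-dihydroflavonols, in which the phenol attacks the protonated oxirane at the benzylic carbon activated by the para-methoxyaryl group with inversion (S to R at C2), the retained oxirane C–O bond becomes the C3 hydroxyl (R), and the same acid methanolyses the MOM acetal while the prenyl group, flanked only by methyl ethers, has no hydroxyl with which to cyclise.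

Step 13
Reactants: 23 (2R,3R)-3-hydroxy-2-(3-hydroxy-4-methoxyphenyl)-5,7-dimethoxy-6-(3-methylbut-2-en-1-yl)-2,3-dihydro-4H-chromen-4-one
Product: 24 (2R,3R)-3,5-dihydroxy-2-(3-hydroxy-4-methoxyphenyl)-7-methoxy-6-(3-methylbut-2-en-1-yl)-2,3-dihydro-4H-chromen-4-one (CNP0146895.1)
Conditions: MgI2·OEt2 (3 equiv), THF, 50 °C; then cold 0.5 M HCl
Reagents that add atoms: none
Why: Chelation-controlled ether cleavage, in which magnesium bound between the C4 carbonyl and the C5 methoxy oxygen activates only that methyl group towards SN2 attack by iodide, so that the C7 and ring B methyl ethers, the prenyl group and both stereocentres (already in the more stable trans arrangement) should be left alone.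

**Compound list**
1 | 3,5-dimethoxyphenol | COc1cc(O)cc(OC)c1 | starting material
2 | triisopropyl(3,5-dimethoxyphenoxy)silane | COc1cc(O[Si](C(C)C)(C(C)C)C(C)C)cc(OC)c1 | intermediate
3 | prenyl bromide (1-bromo-3-methylbut-2-ene) | CC(C)=CCBr | starting material
4 | [2,6-dimethoxy-4-(triisopropylsilyloxy)phenyl]lithium | COc1cc(O[Si](C(C)C)(C(C)C)C(C)C)cc(OC)c1[Li] | intermediate
5 | triisopropyl[3,5-dimethoxy-4-(3-methylbut-2-en-1-yl)phenoxy]silane | COc1cc(O[Si](C(C)C)(C(C)C)C(C)C)cc(OC)c1CC=C(C)C | intermediate
6 | 3,5-dimethoxy-4-(3-methylbut-2-en-1-yl)phenol | COc1cc(O)cc(OC)c1CC=C(C)C | intermediate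
7 | 3,5-dimethoxy-4-(3-methylbut-2-en-1-yl)phenyl N-(propan-2-yl)carbamate | COc1cc(OC(=O)NC(C)C)cc(OC)c1CC=C(C)C | intermediate
8 | 3,5-dimethoxy-4-(3-methylbut-2-en-1-yl)phenyl N-(tert-butyldimethylsilyl)-N-(propan-2-yl)carbamate | COc1cc(OC(=O)N(C(C)C)[Si](C)(C)C(C)(C)C)cc(OC)c1CC=C(C)C | intermediate
9 | 2-lithio-3,5-dimethoxy-4-(3-methylbut-2-en-1-yl)phenyl N-(tert-butyldimethylsilyl)-N-(propan-2-yl)carbamate | COc1cc(OC(=O)N(C(C)C)[Si](C)(C)C(C)(C)C)c([Li])c(OC)c1CC=C(C)C | intermediate
10 | 3,5-dimethoxy-4-(3-methylbut-2-en-1-yl)-2-(trimethylsilyl)phenyl N-(tert-butyldimethylsilyl)-N-(propan-2-yl)carbamate | COc1cc(OC(=O)N(C(C)C)[Si](C)(C)C(C)(C)C)c([Si](C)(C)C)c(OC)c1CC=C(C)C | intermediate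
11 | 3,5-dimethoxy-4-(3-methylbut-2-en-1-yl)-2-(trimethylsilyl)phenyl N-(propan-2-yl)carbamate | COc1cc(OC(=O)NC(C)C)c([Si](C)(C)C)c(OC)c1CC=C(C)C | intermediate
12 | 3,5-dimethoxy-4-(3-methylbut-2-en-1-yl)-2-(trimethylsilyl)phenol | COc1cc(O)c([Si](C)(C)C)c(OC)c1CC=C(C)C | intermediate
13 | 3,5-dimethoxy-4-(3-methylbut-2-en-1-yl)-2-(trimethylsilyl)phenyl trifluoromethanesulfonate | COc1cc(OS(=O)(=O)C(F)(F)F)c([Si](C)(C)C)c(OC)c1CC=C(C)C | intermediate
14 | isovanillin (3-hydroxy-4-methoxybenzaldehyde) | COc1ccc(C=O)cc1O | starting material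
15 | 4-methoxy-3-(methoxymethoxy)benzaldehyde | COCOc1cc(C=O)ccc1OC | intermediate
16 | ethyl (E)-3-[4-methoxy-3-(methoxymethoxy)phenyl]prop-2-enoate | CCOC(=O)/C=C/c1ccc(OC)c(OCOC)c1 | intermediate
17 | ethyl (2R,3S)-3-[4-methoxy-3-(methoxymethoxy)phenyl]oxirane-2-carboxylate | COc1ccc([C@@H]2O[C@H]2C(=O)OCC)cc1OCOC | intermediate
18 | cesium (2R,3S)-3-[4-methoxy-3-(methoxymethoxy)phenyl]oxirane-2-carboxylate | COc1ccc([C@@H]2O[C@H]2C(=O)[O-])cc1OCOC.[Cs+] | intermediate
19 | 3,5-dimethoxy-4-(3-methylbut-2-en-1-yl)benzyne (1,2-didehydrobenzene) | COC1=CC#CC(OC)=C1CC=C(C)C | intermediate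
20 | cesium 2,4-dimethoxy-3-(3-methylbut-2-en-1-yl)-6-{[(2R,3S)-3-[4-methoxy-3-(methoxymethoxy)phenyl]oxirane-2-carbonyl]oxy}benzenide | COc1ccc([C@@H]2O[C@H]2C(=O)Oc2cc(OC)c(CC=C(C)C)c(OC)[c-]2)cc1OCOC.[Cs+] | intermediate
21 | cesium 3,5-dimethoxy-2-[(2R,3S)-3-[4-methoxy-3-(methoxymethoxy)phenyl]oxiran-2-yl]-4-(3-methylbut-2-en-1-yl)-2H-1-benzoxet-2-olate | COc1ccc([C@@H]2O[C@H]2C3([O-])Oc4cc(OC)c(CC=C(C)C)c(OC)c34)cc1OCOC.[Cs+] | intermediate
22 | [(2R,3S)-3-[4-methoxy-3-(methoxymethoxy)phenyl]oxiran-2-yl][6-hydroxy-2,4-dimethoxy-3-(3-methylbut-2-en-1-yl)phenyl]methanone | COc1ccc([C@@H]2O[C@H]2C(=O)c2c(O)cc(OC)c(CC=C(C)C)c2OC)cc1OCOC | intermediate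
23 | (2R,3R)-3-hydroxy-2-(3-hydroxy-4-methoxyphenyl)-5,7-dimethoxy-6-(3-methylbut-2-en-1-yl)-2,3-dihydro-4H-chromen-4-one | COc1ccc([C@H]2Oc3cc(OC)c(CC=C(C)C)c(OC)c3C(=O)[C@@H]2O)cc1O | intermediate
24 | (2R,3R)-3,5-dihydroxy-2-(3-hydroxy-4-methoxyphenyl)-7-methoxy-6-(3-methylbut-2-en-1-yl)-2,3-dihydro-4H-chromen-4-one | COc1ccc([C@H]2Oc3cc(OC)c(CC=C(C)C)c(O)c3C(=O)[C@@H]2O)cc1O | target

**Step count**
Total: 13 steps. Longest linear sequence: 9 steps (steps 1–6, then 11, 12 and 13). The glycidate arm is 4 steps (7–10).

**Steps most likely to fail**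

1. Step 11 (proposed new method).
- What may go wrong: the aryl anion may be protonated before the acyl group migrates, leaving the aryl glycidate ester. The product phenoxide may add to a second aryne. Under the basic conditions the phenoxide may also open the oxirane at the carbon next to the carbonyl.
- Fallback (known chemistry): it sets out from 6, with 15 as partner, and returns to the route at 23. Phenol 6 is converted with MOMCl and i-Pr2NEt into 1,3-dimethoxy-5-(methoxymethoxy)-2-(3-methylbut-2-en-1-yl)benzene F1. Lithiation ortho to the acetal oxygen (n-BuLi, TMEDA, THF, −40 °C) gives [2,4-dimethoxy-6-(methoxymethoxy)-3-(3-methylbut-2-en-1-yl)phenyl]lithium F2. This is acylated with N-methoxy-N-methylacetamide to give 1-[2,4-dimethoxy-6-(methoxymethoxy)-3-(3-methylbut-2-en-1-yl)phenyl]ethan-1-one F3. Claisen–Schmidt condensation of F3 with 15 (KOH, EtOH) gives the (E)-chalcone F4. Julia–Colonna epoxidation (poly-L-leucine, urea–H2O2, DBU, THF) should then give the (2R,3S)-epoxy ketone F5. Methanolic HCl as in step 12 removes both MOM groups and closes ring C to 23.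

2. Step 12.
- What may go wrong: methanol may compete with the phenol as nucleophile at the benzylic oxirane carbon. HCl may add across the prenyl double bond. The aryl group may migrate in the opened cation.

3. Step 9.
- What may go wrong: oxygen transfer to the ester-conjugated olefin may be slow while the ketone catalyst decays, giving incomplete conversion or eroded enantioselectivity. The electron-rich benzylic oxirane may also be opened hydrolytically in the aqueous buffer.
- Fallback: it sets out from 15 and returns at 18. Darzens condensation of 15 with methyl chloroacetate and NaOMe in MeOH gives racemic methyl trans-3-[4-methoxy-3-(methoxymethoxy)phenyl]oxirane-2-carboxylate F6. Enantioselective hydrolysis with Serratia marcescens lipase (toluene, pH 8 buffer) consumes the (2S,3R) ester and leaves methyl (2R,3S)-3-[4-methoxy-3-(methoxymethoxy)phenyl]oxirane-2-carboxylate F7. F7 is saponified with CsOH·H2O as in step 10 to give 18.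

**Further compounds**
F1 | step 11 | 1,3-dimethoxy-5-(methoxymethoxy)-2-(3-methylbut-2-en-1-yl)benzene | COCOc1cc(OC)c(CC=C(C)C)c(OC)c1
F2 | step 11 | [2,4-dimethoxy-6-(methoxymethoxy)-3-(3-methylbut-2-en-1-yl)phenyl]lithium | COCOc1cc(OC)c(CC=C(C)C)c(OC)c1[Li]
F3 | step 11 | 1-[2,4-dimethoxy-6-(methoxymethoxy)-3-(3-methylbut-2-en-1-yl)phenyl]ethan-1-one | COCOc1cc(OC)c(CC=C(C)C)c(OC)c1C(C)=O
F4 | step 11 | (E)-1-[2,4-dimethoxy-6-(methoxymethoxy)-3-(3-methylbut-2-en-1-yl)phenyl]-3-[4-methoxy-3-(methoxymethoxy)phenyl]prop-2-en-1-one | COCOc1cc(OC)c(CC=C(C)C)c(OC)c1C(=O)/C=C/c1ccc(OC)c(OCOC)c1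
F5 | step 11 | [2,4-dimethoxy-6-(methoxymethoxy)-3-(3-methylbut-2-en-1-yl)phenyl][(2R,3S)-3-[4-methoxy-3-(methoxymethoxy)phenyl]oxiran-2-yl]methanone | COc1ccc([C@@H]2O[C@H]2C(=O)c2c(OCOC)cc(OC)c(CC=C(C)C)c2OC)cc1OCOC
F6 | step 9 | racemic methyl trans-3-[4-methoxy-3-(methoxymethoxy)phenyl]oxirane-2-carboxylate (both enantiomers) | COc1ccc([C@@H]2O[C@H]2C(=O)OC)cc1OCOC.COc1ccc([C@H]2O[C@@H]2C(=O)OC)cc1OCOC
F7 | step 9 | methyl (2R,3S)-3-[4-methoxy-3-(methoxymethoxy)phenyl]oxirane-2-carboxylate | COc1ccc([C@@H]2O[C@H]2C(=O)OC)cc1OCOC
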